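**Plan**

1. Longipinane numbering is used: C-1 ketone carbon, C-2=C-3 alkene (methyl on C-3), C-4/C-11 and C-5/C-10 the cyclobutane carbons, C-6 the CMe2 carbon, C-7 the angelate carbon, C-8 the CH2, C-9 the acetate carbon. Retrosynthesis: remove the C-1 oxygen and the two acyl groups, cut the cyclobutane bond C-4–C-10, then cut together the two seven-membered-ring bonds C-5–C-6 and C-8–C-9.
2. Enabling feature: C-6(Me2)–C-7(O)–C-8H2 is a 3-methylbutan-2-one unit. Its C-6 is allylically transposed (C-5/C-4/C-3) to the methyl-bearing ring carbon C-3, and its C-8 lies 1,3 to the C-9 oxygen. A tertiary allylic β-keto ester on C-3 can therefore hand C-6 to C-5 with loss of CO2, and the freed methyl ketone can close onto a C-9 ester.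
3. Forward: the six-membered ring comes from the chiral pool (1); the side chain is taken to an ester; the key decarboxylative allylation/Dieckmann step closes the seven-membered ring; epoxide opening by the diketone dianion closes the cyclobutane; then alkene, carbinols, esters and the C-1 ketone.
4. Stereochemistry: C-11 from 1; C-5 by 1,3-transfer from the C-3 carbinol (double inversion on palladium); C-4 and C-10 by anti epoxidation and backside opening inside the cis-fused bicycle.
5. C-9 by CBS reduction; C-7 by Evans–Tishchenko 1,3-anti reduction, which also places the acetate.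

Key step: step 5

Remark: 1 (the limonene-derived p-mentha-2,8-dien-1-ol isomer with hydroxyl cis to isopropenyl), diketene 6 and angelic acid 16 are taken as commercially available. The side-chain carbon that becomes C-10 is carried as an epimer mixture because step 7 planarises it.

**Route**

Step 1
Reactants: 1 (1S,4R)-1-methyl-4-(prop-1-en-2-yl)cyclohex-2-en-1-ol
Product: 3 (1S,4R)-4-(1-hydroxypropan-2-yl)-1-methylcyclohex-2-en-1-ol, via B-alkyl borane 2 (not isolated)
Conditions: 9-BBN (1.3 equiv), THF, 0 → 25 °C; then NaOH, H2O2, 0 °C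
Reagents that add atoms: hydrogen peroxide (OO)
Why: Anti-Markovnikov hydroboration–oxidation, in which the bulky dialkylborane should add only to the 1,1-disubstituted isopropenyl group and not to the cis-disubstituted ring alkene; the new methyl-bearing centre (future C-10) may form as either epimer because it is planarised in step 7.

Step 2
Reactants: 3 (1S,4R)-4-(1-hydroxypropan-2-yl)-1-methylcyclohex-2-en-1-ol
Product: 5 methyl 2-[(1R,4S)-4-hydroxy-4-methylcyclohex-2-en-1-yl]propanoate, via hydroxy acid 4 (not isolated)
Conditions: TEMPO (10 mol %), PhI(OAc)2 (2.2 equiv), MeCN–H2O (pH 7), 0 → 25 °C; then MeI, K2CO3, DMF, 25 °C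
Reagents that add atoms: water (O); iodomethane (CI)
Why: Oxoammonium (TEMPO) oxidation should take the primary alcohol through the aldehyde hydrate to the acid without touching the tertiary allylic alcohol or the alkene (a chromium oxidant would risk allylic transposition), and carboxylate O-methylation then gives the ester; no stereocentre is created.

Step 3
Reactants: 5 methyl 2-[(1R,4S)-4-hydroxy-4-methylcyclohex-2-en-1-yl]propanoate; 6 diketene
Product: 7 (1S,4R)-4-(1-methoxy-1-oxopropan-2-yl)-1-methylcyclohex-2-en-1-yl 3-oxobutanoate
Conditions: 6 (1.3 equiv), DMAP (5 mol %), Et3N (0.2 equiv), CH2Cl2, −20 → 25 °C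
Reagents that add atoms: none
Why: DMAP-catalysed acetoacetylation (ring opening of diketene through the acylpyridinium) works on hindered tertiary alcohols below room temperature, well under the temperature at which a tertiary allylic acetoacetate would undergo Carroll rearrangement; the carbinol configuration is untouched.

Step 4
Reactants: 7 (1S,4R)-4-(1-methoxy-1-oxopropan-2-yl)-1-methylcyclohex-2-en-1-yl 3-oxobutanoate
Product: 8 (1S,4R)-4-(1-methoxy-1-oxopropan-2-yl)-1-methylcyclohex-2-en-1-yl 2,2-dimethyl-3-oxobutanoate
Conditions: MeI (4 equiv), Cs2CO3 (3 equiv), DMF, 25 °C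
Reagents that add atoms: iodomethane (CI)
Why: Double C-alkylation of the β-keto ester with a mild base that leaves the side-chain ester α-hydrogen alone installs the future gem-dimethyl group of C-6 and removes both acidic hydrogens, so that the enolate can later arise only by decarboxylation.

Step 5
Reactants: 8 (1S,4R)-4-(1-methoxy-1-oxopropan-2-yl)-1-methylcyclohex-2-en-1-yl 2,2-dimethyl-3-oxobutanoate
Product: 10 (4aR,9aR)-2,5,9,9-tetramethyl-3,4,4a,5,9,9a-hexahydro-6H-benzo[7]annulene-6,8(7H)-dione, via methyl ketone 9 (not isolated)
Conditions: Pd(PPh3)4 (5 mol %), THF, 25 °C, until CO2 evolution ends; then t-BuOK (2.5 equiv), 0 → 25 °C, same flask; aqueous HCl work-up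
Reagents that add atoms: none
Why: Zerovalent palladium ionises the tertiary allylic β-keto ester anti to the leaving carboxylate, and loss of CO2 from the 2,2-dimethyl-3-oxobutanoate (no α-hydrogen, so alkylation cannot precede decarboxylation) gives the tetrasubstituted enolate of 3-methylbutan-2-one regiospecifically; this enolate should attack the unsubstituted terminus of the 1-methylcyclohexenyl π-allyl complex anti to palladium, forming C-5–C-6 and moving the double bond to C-3/C-4 (Tsuji–Trost-type decarboxylative allylic alkylation, the closest known type being the decarboxylative allylation of allyl α,α-disubstituted β-keto esters). The double inversion delivers C-6 to the face that the ester oxygen occupied, which is cis to the C-11 side chain, so the C-3 carbinol stereocentre of 8 is traded for the C-5 stereocentre and the cis ring fusion needed in step 7 is secured by the substrate; attack at the methyl-bearing terminus would join two fully substituted carbons and is disfavoured. t-BuOK then generates the methyl-ketone enolate at C-8, which closes the seven-membered ring by Dieckmann-type Claisen condensation onto the side-chain ester (7-exo-trig addition, then loss of methoxide), forming C-8–C-9. No other stereocentre is fixed, since C-10 stays a mixture until step 7. The selectivities needed are regio- and facial control in the allylation and use of the C-8 rather than the C-10 enolate in the closure; the first two follow from the ion-pair geometry and substitution pattern, the last from reversibility, because only the C-8 pathway ends in the stabilised 1,3-diketonate.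

Step 6
Reactants: 10 (4aR,9aR)-2,5,9,9-tetramethyl-3,4,4a,5,9,9a-hexahydro-6H-benzo[7]annulene-6,8(7H)-dione
Product: 11 1,2-epoxide of 10 with the oxirane oxygen on the face opposite to the seven-membered ring
Conditions: m-CPBA, NaHCO3, CH2Cl2, 0 °C
Reagents that add atoms: 3-chloroperoxybenzoic acid (OOC(=O)c1cccc(Cl)c1)
Why: Prilezhaev epoxidation of the only alkene should occur from the convex face of the cis-fused bicycle, anti to the quaternary C-6 on the neighbouring carbon, which places the oxirane oxygen trans to C-6 as required for backside attack by C-10.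

Step 7
Reactants: 11 1,2-epoxide of 10
Product: 12 (3R,4S,5R,10S,11R)-3-hydroxylongipinane-7,9-dione
Conditions: LiN(i-Pr)2 (2.5 equiv), THF–DMPU, −78 → 0 °C; then AcOH
Reagents that add atoms: none
Why: The 1,3-diketone dianion has its only γ-hydrogen at C-10, and this γ-carbanion should open the epoxide intramolecularly at the secondary carbon C-4 with inversion (4-exo-tet C-alkylation, preferred over attack at the tertiary carbon), forming the cyclobutane; C-4 is set by the inversion, C-10 by the ring system (C-9 must stay in the seven-membered ring, so the methyl is exo), and C-3 keeps the epoxide oxygen.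

Step 8
Reactants: 12 (3R,4S,5R,10S,11R)-3-hydroxylongipinane-7,9-dione
Product: 13 (4R,5R,10S,11R)-longipin-2-ene-7,9-dione
Conditions: Burgess reagent, PhMe, 60 °C
Reagents that add atoms: none
Why: Burgess dehydration (syn elimination through the sulfamate ester, avoiding a free cation that could trigger cyclobutane migration) should give the endocyclic trisubstituted alkene, because elimination towards the bridgehead C-4 is forbidden and the ring methylene gives the more substituted alkene; the C-3 stereocentre is removed.

Step 9
Reactants: 13 (4R,5R,10S,11R)-longipin-2-ene-7,9-dione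
Product: 14 (4R,5R,9R,10S,11R)-9-hydroxylongipin-2-en-7-one
Conditions: (S)-2-methyl-CBS-oxazaborolidine (0.2 equiv), BH3·SMe2 (0.6 equiv), THF, −30 °C; then MeOH
Reagents that add atoms: none
Why: CBS reduction is reagent-controlled: the C-9 carbonyl, flanked by the tied-back cyclobutane carbon C-10, should react before the C-7 carbonyl shielded by the gem-dimethyl carbon, and the (S)-catalyst, reading C-10 as the large and C-8 as the small group, should give the (9R)-alcohol.

Step 10
Reactants: 14 (4R,5R,9R,10S,11R)-9-hydroxylongipin-2-en-7-one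
Product: 15 (4R,5R,7R,9R,10S,11R)-7-hydroxylongipin-2-en-9-yl acetate
Conditions: MeCHO (5 equiv), SmI2 (0.3 equiv), THF, −10 °C
Reagents that add atoms: acetaldehyde (CC=O)
Why: Evans–Tishchenko reduction: the samarium-bound hemiacetal formed from the C-9 hydroxyl and acetaldehyde transfers hydride intramolecularly to the C-7 carbonyl through a six-membered transition state, which should give the 1,3-anti (7R) alcohol and leave the oxidised aldehyde as the C-9 acetate.

Step 11
Reactants: 15 (4R,5R,7R,9R,10S,11R)-7-hydroxylongipin-2-en-9-yl acetate; 16 angelic acid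
Product: 17 (4R,5R,7R,9R,10S,11R)-9-acetoxylongipin-2-en-7-yl (Z)-2-methylbut-2-enoate
Conditions: 16, 2,4,6-trichlorobenzoyl chloride, Et3N, PhMe, 25 °C; then 15, 80 °C
Reagents that add atoms: none
Why: Yamaguchi-type esterification through the mixed 2,4,6-trichlorobenzoic anhydride should acylate the hindered neopentyl C-7 hydroxyl without a nucleophilic catalyst, conditions under which the (Z)-geometry of the angelate is retained; no ring stereocentre changes.

Step 12
Reactants: 17 (4R,5R,7R,9R,10S,11R)-9-acetoxylongipin-2-en-7-yl (Z)-2-methylbut-2-enoate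
Product: 18 (4R,5S,7R,9R,10R,11R)-9-acetoxy-1-oxolongipin-2-en-7-yl (Z)-2-methylbut-2-enoate
Conditions: Rh2(cap)4 (dirhodium tetrakis(caprolactamate), 1 mol %), t-BuOOH (5 equiv), K2CO3 (0.5 equiv), CH2Cl2, 25 °C
Reagents that add atoms: tert-butyl hydroperoxide (CC(C)(C)OO)
Why: Dirhodium-catalysed allylic C–H oxidation with tert-butyl hydroperoxide should convert the ring methylene C-1 next to the C-2/C-3 alkene into the conjugated ketone, with the site preference of the α-pinene to verbenone oxidation (the bridgehead C-4 hydrogen and the C-3 methyl are less reactive, and the angelate alkene is electron-poor); no stereocentre is formed.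

**Compound list**

1 | (1S,4R)-1-methyl-4-(prop-1-en-2-yl)cyclohex-2-en-1-ol (hydroxyl cis to isopropenyl) | C[C@@]1(O)C=C[C@H](C(C)=C)CC1 | starting material
2 | B-alkyl-9-borabicyclo[3.3.1]nonane adduct of 1 (boron on the former =CH2 carbon) | C[C@@]1(O)C=C[C@H](C(C)CB2C3CCCC2CCC3)CC1 | intermediate
3 | (1S,4R)-4-(1-hydroxypropan-2-yl)-1-methylcyclohex-2-en-1-ol (both side-chain epimers) | C[C@@]1(O)C=C[C@H](C(C)CO)CC1 | intermediate
4 | 2-[(1R,4S)-4-hydroxy-4-methylcyclohex-2-en-1-yl]propanoic acid (side-chain epimers) | C[C@@]1(O)C=C[C@H](C(C)C(O)=O)CC1 | intermediate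
5 | methyl 2-[(1R,4S)-4-hydroxy-4-methylcyclohex-2-en-1-yl]propanoate (side-chain epimers) | C[C@@]1(O)C=C[C@H](C(C)C(=O)OC)CC1 | intermediate
6 | diketene (4-methylideneoxetan-2-one) | C=C1CC(=O)O1 | starting material
7 | (1S,4R)-4-(1-methoxy-1-oxopropan-2-yl)-1-methylcyclohex-2-en-1-yl 3-oxobutanoate | CC(=O)CC(=O)O[C@]1(C)C=C[C@H](C(C)C(=O)OC)CC1 | intermediate
8 | (1S,4R)-4-(1-methoxy-1-oxopropan-2-yl)-1-methylcyclohex-2-en-1-yl 2,2-dimethyl-3-oxobutanoate | CC(=O)C(C)(C)C(=O)O[C@]1(C)C=C[C@H](C(C)C(=O)OC)CC1 | intermediate
9 | methyl 2-[(1R,2R)-4-methyl-2-(2-methyl-3-oxobutan-2-yl)cyclohex-3-en-1-yl]propanoate (ring substituents cis) | CC1=C[C@H](C(C)(C)C(C)=O)[C@H](C(C)C(=O)OC)CC1 | intermediate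
10 | (4aR,9aR)-2,5,9,9-tetramethyl-3,4,4a,5,9,9a-hexahydro-6H-benzo[7]annulene-6,8(7H)-dione (cis-fused; C-5 epimers) | CC1=C[C@@H]2C(C)(C)C(=O)CC(=O)C(C)[C@@H]2CC1 | intermediate
11 | 1,2-epoxide of 10, oxirane oxygen on the face opposite to the seven-membered ring | C[C@]12O[C@H]1[C@@H]3C(C)(C)C(=O)CC(=O)C(C)[C@@H]3CC2 | intermediate
12 | (3R,4S,5R,10S,11R)-3-hydroxylongipinane-7,9-dione | O=C1CC(=O)[C@@]2(C)[C@@H]3CC[C@@](C)(O)[C@H]2[C@@H]3C1(C)C | intermediate
13 | (4R,5R,10S,11R)-longipin-2-ene-7,9-dione | O=C1CC(=O)[C@@]2(C)[C@@H]3CC=C(C)[C@H]2[C@@H]3C1(C)C | intermediate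
14 | (4R,5R,9R,10S,11R)-9-hydroxylongipin-2-en-7-one | O=C1C[C@@H](O)[C@@]2(C)[C@@H]3CC=C(C)[C@H]2[C@@H]3C1(C)C | intermediate
15 | (4R,5R,7R,9R,10S,11R)-7-hydroxylongipin-2-en-9-yl acetate | O[C@@H]1C[C@@H](OC(C)=O)[C@@]2(C)[C@@H]3CC=C(C)[C@H]2[C@@H]3C1(C)C | intermediate
16 | angelic acid, (Z)-2-methylbut-2-enoic acid | C/C=C(/C)C(=O)O | starting material
17 | (4R,5R,7R,9R,10S,11R)-9-acetoxylongipin-2-en-7-yl (Z)-2-methylbut-2-enoate | C/C=C(/C)C(=O)O[C@@H]1C[C@@H](OC(C)=O)[C@@]2(C)[C@@H]3CC=C(C)[C@H]2[C@@H]3C1(C)C | intermediate
18 | (4R,5S,7R,9R,10R,11R)-9-acetoxy-1-oxolongipin-2-en-7-yl (Z)-2-methylbut-2-enoate | C/C=C(/C)C(=O)O[C@@H]1C[C@@H](OC(C)=O)[C@@]2(C)[C@@H]3C(=O)C=C(C)[C@H]2[C@@H]3C1(C)C | target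

Total step count: 12. Longest linear sequence: 12 steps (from 1).

**Steps most likely to fail**

Step 5. What may go wrong: loss of stereochemical fidelity when the allylpalladium intermediate is captured (inner-sphere delivery, or epimerisation of the π-allyl complex, either of which would place C-6 trans to the side chain), or β-hydride elimination to a diene. The fallback uses a sigmatropic shift instead of an ion pair; it sets out from 5 and returns at 9. Compound 5 is acylated with isobutyric anhydride and DMAP to the 2-methylpropanoate ester F1. Ireland–Claisen rearrangement of its silyl ketene acetal (LiN(i-Pr)2, Me3SiCl, THF, −78 → 60 °C) is suprafacial and should give the carboxylic acid F2 with C-6 delivered cis to the side chain. Oxalyl chloride gives the acid chloride F3, and Me2CuLi at −78 °C should convert it into methyl ketone 9 without touching the methyl ester. Compound 9 is then cyclised with t-BuOK to 10 as in step 5.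

Step 7. What may go wrong: O-alkylation of the diketonate, base-induced isomerisation of the epoxide to an allylic alcohol, or a sluggish 4-exo closure at the hindered epoxide carbon. The fallback replaces epoxide opening by sulfonate displacement; it sets out from 11 and returns at 13. Hydrolytic opening of 11 (dilute HClO4, THF–H2O; water attacks the tertiary carbon with inversion) gives the trans-diol F4. MsCl/pyridine followed by Me3SiOTf/2,6-lutidine gives the secondary mesylate with the tertiary hydroxyl silylated, F5. LiN(i-Pr)2 (2.5 equiv) should then close the cyclobutane by backside displacement of the mesylate to give the silyl ether F6. HF·pyridine gives the C-3 epimeric alcohol F7, which Burgess dehydration converts into 13.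

Step 9. What may go wrong: poor site selectivity between the two neopentyl ketones, or over-reduction. The fallback differentiates the oxygens by acylation rather than by the Tishchenko step; it sets out from 13 and returns at 15. Exhaustive reduction with excess BH3·SMe2 and stoichiometric (S)-2-methyl-CBS-oxazaborolidine should give the (7R,9R)-diol F8, both carbinols being set by the catalyst. Monoacetylation of the less hindered C-9 hydroxyl (Ac2O, pyridine, 0 °C) then gives 15.

Further compounds
F1 | step 5 | (1S,4R)-4-(1-methoxy-1-oxopropan-2-yl)-1-methylcyclohex-2-en-1-yl 2-methylpropanoate | CC(C)C(=O)O[C@]1(C)C=C[C@H](C(C)C(=O)OC)CC1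
F2 | step 5 | 2-[(1R,6R)-6-(1-methoxy-1-oxopropan-2-yl)-3-methylcyclohex-2-en-1-yl]-2-methylpropanoic acid | CC1=C[C@H](C(C)(C)C(O)=O)[C@H](C(C)C(=O)OC)CC1
F3 | step 5 | 2-[(1R,6R)-6-(1-methoxy-1-oxopropan-2-yl)-3-methylcyclohex-2-en-1-yl]-2-methylpropanoyl chloride | CC1=C[C@H](C(C)(C)C(Cl)=O)[C@H](C(C)C(=O)OC)CC1
F4 | step 7 | trans-1,2-diol from 11 (secondary hydroxyl anti and tertiary hydroxyl syn to the seven-membered ring) | C[C@@]1(O)[C@@H](O)[C@@H]2C(C)(C)C(=O)CC(=O)C(C)[C@@H]2CC1
F5 | step 7 | secondary methanesulfonate, tertiary trimethylsilyl ether of F4 | C[C@@]1(O[Si](C)(C)C)[C@@H](OS(C)(=O)=O)[C@@H]2C(C)(C)C(=O)CC(=O)C(C)[C@@H]2CC1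
F6 | step 7 | (3S,4S,5R,10S,11R)-3-(trimethylsilyloxy)longipinane-7,9-dione | O=C1CC(=O)[C@@]2(C)[C@@H]3CC[C@](C)(O[Si](C)(C)C)[C@H]2[C@@H]3C1(C)C
F7 | step 7 | (3S,4S,5R,10S,11R)-3-hydroxylongipinane-7,9-dione | O=C1CC(=O)[C@@]2(C)[C@@H]3CC[C@](C)(O)[C@H]2[C@@H]3C1(C)C
F8 | step 9 | (4R,5R,7R,9R,10S,11R)-longipin-2-ene-7,9-diol | O[C@@H]1C[C@@H](O)[C@@]2(C)[C@@H]3CC=C(C)[C@H]2[C@@H]3C1(C)C
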